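## Analysis of the target

Numbering used throughout: C1 (benzoate carbon next to the quaternary centre), C2=C3, C4 (benzoate), C5 (secondary hydroxyl), C6 (quaternary carbinol), exocyclic C7 (hydroxymethyl). The target is compound 13.

- 13 is a cyclohex-2-ene in which all four sp3 ring carbons (C1, C4, C5, C6) carry oxygen. C6 is a tertiary carbinol that also bears C7.
- The benzoates at C1 and C4 are cis to each other and to C7 (upper face). The hydroxyls at C5 and C6 are cis to each other on the lower face. This is a conduritol A pattern whose mirror symmetry is broken only by C7, so absolute configuration is the central problem.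
- Five oxygens must be told apart: two secondary allylic ones are benzoylated, while a primary, a secondary and a tertiary hydroxyl stay free.
- The compound is sensitive to base. The C1 benzoate lies 1,3 to the free primary hydroxyl and the C4 benzoate 1,2 to the C5 hydroxyl, so acyl shifts are easy. Both esters are allylic.
- The feature that invites the key move sits on ring C1–C6: each benzoate is allylic to C2=C3 and trans to the free hydroxyl on the neighbouring carbon (C1–OBz/C6–OH and C4–OBz/C5–OH). That is twice the signature of an anti opening of an allylic epoxide by benzoate, on either side of the C5–C6 bond.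
- The carbon skeleton is that of benzyl alcohol. 13 is therefore read as benzyl alcohol at the oxidation level of an arene dioxide, opened twice by benzoic acid. Each oxygen is then differentiated when it is introduced, and no hydroxyl at C5 or C6 needs a protecting group.
- The difficulty is that the two epoxides cannot coexist with the ring diene (arene oxide/oxepin tautomerism would racemise and aromatise). The two openings must be separated in time, and all control must come from the C6 carbinol.

## Retrosynthetic reasoning

**13 ⇒ 12.** Only the C7–O silyl ether is removed. C7–OH is masked from step 5 on because a free primary hydroxyl would accept the C1 benzoate, take part in the bromination, and direct the second epoxidation to the wrong face.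

**12 ⇒ 10 + 6 (key disconnection).** The C4–O(benzoate) bond is cut and O5 is traced back to an epoxide across C4–C5 on the face of the C6 hydroxyl. Forward, the tertiary hydroxyl of 10 must direct epoxidation to C4=C5 (not C2=C3) on its own face, and 6 must open the oxirane at allylic C4 with inversion. This one operation sets C4 and C5, installs the second benzoate and the last hydroxyl, and fixes the 1,4-cis relation of the esters. The precursor 10 is flat at four of its six ring carbons.

**10 ⇒ 8.** The C2=C3/C4=C5 diene is taken back to the single C3=C4 alkene of 8 (bromination, twofold dehydrobromination). The second unsaturation is added only after the first epoxide has been opened, so an arene-oxide-type intermediate is never formed. The quaternary C6 prevents simple aromatisation of 10.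

**8 ⇒ 7 ⇒ 5 + 6.** The C1–O(benzoate) bond is cut in the same way: anti opening of epoxy alcohol 5 at the secondary epoxide carbon by 6, under chelation to the primary hydroxyl. This sets C1 (inversion) and reveals the C6 hydroxyl (retention), already trans to the ester. Silylation of the primary hydroxyl gives 8.

**5 ⇒ 4.** The epoxide is the product of a tartrate-controlled epoxidation of the allylic alcohol 4. This is the only step that needs an external source of chirality. It fixes the quaternary C6, the hardest centre, together with C1, and leaves the remote ring alkene untouched.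

**4 ⇒ 3 ⇒ 1 + 2.** The skipped diene ring comes from a Diels–Alder reaction of 1 with 2 and reduction of the ester. All 21 carbons of 13 then derive from 1, 2 and 6.

## Alternatives that were turned down

**Alternative 1:** the textbook carbasugar route, disconnecting C2=C3.
- Forward key step: ring-closing metathesis of the acyclic diene A1 (in protected form) with the second-generation Grubbs catalyst.
- Reason for rejection: the metathesis forms the one bond that needs no stereocontrol. All four stereocentres, including the tertiary carbinol, would have to be built on an open chain (chiral-pool aldose, C-hydroxymethylation of a ketone with uncertain facial control, two vinyl additions). Five oxygens would need orthogonal protection so that exactly two secondary ones end as benzoates. A realistic count is twelve steps or more.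

**Alternative 2:** disconnecting both allylic C–O bonds (C1–O and C4–O) as a [4+2] addition of singlet oxygen to a 5,6-cis-dioxygenated cyclohexa-1,3-diene.
- Forward key step: photo-oxygenation anti to the acetonide of the microbial ipso,ortho-dihydrodiol A2 (from 6 by a benzoate dioxygenase), then O–O reduction and benzoylation.
- Reason for rejection: the enzyme gives only the (1S,2R) diol A2. Its secondary carbinol carbon is R and would become C5 with unchanged priority order, whereas C5 of 13 is S. The sequence therefore ends in A3, the mirror image of 13.
- A chemical surrogate of the right series, diene acetonide A4, could be made from 4 by asymmetric dihydroxylation with a dihydroquinine-derived ligand, ketalisation and bromination–dehydrobromination. It costs about ten steps, three protecting groups and two separate benzoylations of hydroxyls that must first be told apart from C7–OH. Its enantioselectivity on a cyclic trisubstituted alkene is less secure than that of step 3. It is also the route most chemists would draw first.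

**Alternative 3:** disconnecting C1–C6 and C4–C5 in a Diels–Alder reaction.
- Forward key step: [4+2] of the dibenzoyloxy diene A5 with the enediol-carbonate aldehyde A6 to give adduct A7, which would build the ring and all four stereocentres at once.
- Reason for rejection: both partners are poor. A5 is only weakly activated by its acyloxy groups, and A6 is a captodative, trisubstituted alkene. Forcing thermal conditions would be needed. The required topology (formyl endo, dioxolone exo) has no strong bias, and the new quaternary centre is flanked by two substituted carbons. No catalytic asymmetric variant can be defended for a β-oxygenated α-oxy enal, and A6 itself is not readily available.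

Key step: step 7

Remark on the chemistry: ring positions of all intermediates are quoted in the numbering of 13. The sense of the tartrate-controlled epoxidation is assigned by analogy with simple (E)-allylic alcohols, which give (2S,3S) epoxy alcohols with the L-(+) ligand. On that basis the D-(−) ligand is required here.

## Route

Step 1
Reactants: 1 buta-1,3-diene; 2 methyl propiolate
Product: 3 methyl cyclohexa-1,4-diene-1-carboxylate
Conditions: PhMe, hydroquinone (cat.), sealed vessel, 110 °C
Reagents that add atoms: none
Why: Thermal Diels–Alder reaction of the diene with the acetylenic ester gives the skipped 1,4-diene directly; no stereocentre is formed and the symmetric diene leaves no regiochemical question.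

Step 2
Reactants: 3 methyl cyclohexa-1,4-diene-1-carboxylate
Product: 4 (cyclohexa-1,4-dien-1-yl)methanol
Conditions: i-Bu2AlH (2.2 equiv), CH2Cl2, −78 to 0 °C; aq. KNaC4H4O6
Reagents that add atoms: none
Why: 1,2-Reduction of the conjugated ester by the aluminium hydride stops at the allylic alcohol and leaves both ring double bonds untouched.

Step 3
Reactants: 4 (cyclohexa-1,4-dien-1-yl)methanol
Product: 5 [(1R,6R)-7-oxabicyclo[4.1.0]hept-3-en-1-yl]methanol
Conditions: Ti(OiPr)4 (10 mol %), D-(−)-diisopropyl tartrate (12 mol %), t-BuOOH (2 equiv), 4 Å molecular sieves, CH2Cl2, −20 °C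
Reagents that add atoms: tert-butyl hydroperoxide, CC(C)(C)OO (one oxygen atom)
Why: Katsuki–Sharpless asymmetric epoxidation; only the double bond allylic to the hydroxyl reacts, and the D-(−) tartrate should deliver oxygen to the face that gives the (1R,6R) epoxide, in which the future C6–O and C1–O bonds lie on the lower face. The quaternary centre C6 of 13 is set here.

Step 4
Reactants: 5 [(1R,6R)-7-oxabicyclo[4.1.0]hept-3-en-1-yl]methanol; 6 benzoic acid
Product: 7 (1S,6R)-6-hydroxy-6-(hydroxymethyl)cyclohex-3-en-1-yl benzoate
Conditions: PhCO2H (1.2 equiv), Ti(OiPr)4 (1.5 equiv), CH2Cl2, 0 °C to rt; aq. tartaric acid work-up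
Reagents that add atoms: none
Why: Titanium-mediated opening of a 2,3-epoxy alcohol: the epoxide chelated through the primary alkoxide is attacked by benzoate at the secondary carbon remote from the carbinol (C1) with inversion, not at the quaternary carbon. The ester ends on the upper face, trans to the tertiary hydroxyl that keeps the epoxide oxygen; 7 should be crystalline, which allows enantiomeric enrichment.

Step 5
Reactants: 7 (1S,6R)-6-hydroxy-6-(hydroxymethyl)cyclohex-3-en-1-yl benzoate
Product: 8 (1S,6R)-6-{[(tert-butyldimethylsilyl)oxy]methyl}-6-hydroxycyclohex-3-en-1-yl benzoate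
Conditions: t-BuMe2SiCl (1.1 equiv), imidazole, CH2Cl2, 0 °C
Reagents that add atoms: tert-butyldimethylsilyl chloride, CC(C)(C)[Si](C)(C)Cl
Why: Selective silylation of the primary hydroxyl (the tertiary one is inert under these conditions). The ether blocks the 1,3-acyl shift from O1 to O7, bromo-etherification in step 6 and hydroxyl direction to the upper face in step 7.

Step 6
Reactants: 8 (1S,6R)-6-{[(tert-butyldimethylsilyl)oxy]methyl}-6-hydroxycyclohex-3-en-1-yl benzoate
Product: 10 (1S,6R)-6-{[(tert-butyldimethylsilyl)oxy]methyl}-6-hydroxycyclohexa-2,4-dien-1-yl benzoate, via trans-dibromide 9 (not isolated)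
Conditions: Br2 (1.05 equiv), CH2Cl2, −78 °C; then DBU (4 equiv), THF, 60 °C
Reagents that add atoms: bromine, BrBr (both atoms enter 9 and leave again as bromide before 10)
Why: Anti addition of bromine to the isolated alkene, then twofold E2 elimination through the antiperiplanar hydrogens at C2 and C5. Both trans dibromides converge on the one conjugated diene, no stereocentre is touched, and the quaternary C6 prevents aromatisation.

Step 7
Reactants: 10 (1S,6R)-6-{[(tert-butyldimethylsilyl)oxy]methyl}-6-hydroxycyclohexa-2,4-dien-1-yl benzoate; 6 benzoic acid
Product: 12 (1S,4R,5S,6S)-6-{[(tert-butyldimethylsilyl)oxy]methyl}-5,6-dihydroxycyclohex-2-ene-1,4-diyl dibenzoate, via syn-epoxide 11 (not isolated)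
Conditions: VO(acac)2 (5 mol %), t-BuOOH (1.2 equiv), CH2Cl2, 0 °C; then PhCO2H (1.5 equiv), Ti(OiPr)4 (1.2 equiv), 0 °C to rt
Reagents that add atoms: tert-butyl hydroperoxide, CC(C)(C)OO (one oxygen atom)
Why: The tertiary C6 hydroxyl of 10 forms a vanadate ester with the oxovanadium alkyl peroxide, and oxygen is transferred within this ester to the adjacent C4=C5 bond on the hydroxyl (lower) face, closing the transient oxirane ring of 11 by concerted syn addition (closest known type: vanadium-catalysed epoxidation of allylic alcohols). The C2=C3 bond is not touched, because its only allylic oxygen is the non-coordinating, electron-withdrawing C1 benzoate. Ti(OiPr)4 then ties the C6 alkoxide and the cis oxirane oxygen into a five-membered chelate, and benzoate attacks C4 from the upper face, anti to the breaking C–O bond (closest known type: titanium-mediated C3-selective opening of 2,3-epoxy alcohols). C5 is controlled by hydroxyl delivery from C6 and keeps the epoxide oxygen as its free hydroxyl; C4 is controlled by the SN2 inversion, which places the new benzoate trans to O5 and cis to the C1 benzoate. The step needs three selectivities: site (C4=C5 over C2=C3), face (syn to O6, reinforced by the C7 silyl ether and the C1 benzoate, which screen the upper face) and regiochemistry of opening (C4 over C5 and over conjugate attack at C2). The last is secured by the allylic activation of C4, by the chelate, by the neopentyl position of C5 next to quaternary C6 and by the C1 benzoate, which deactivates and screens C2. No protecting group is needed at O5 or O6, because the benzoate enters only where the epoxide opens.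

Step 8
Reactants: 12 (1S,4R,5S,6S)-6-{[(tert-butyldimethylsilyl)oxy]methyl}-5,6-dihydroxycyclohex-2-ene-1,4-diyl dibenzoate
Product: 13 (1S,4R,5S,6S)-5,6-dihydroxy-6-(hydroxymethyl)cyclohex-2-ene-1,4-diyl dibenzoate
Conditions: HF·pyridine, pyridine, THF, 0 °C to rt
Reagents that add atoms: none
Why: Fluoride cleavage of the primary silyl ether under mildly acidic, non-basic conditions, so that neither benzoate should migrate to a free hydroxyl; no stereocentre is affected.

## Compound list

1 | buta-1,3-diene | C=CC=C | starting material
2 | methyl propiolate | COC(=O)C#C | starting material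
3 | methyl cyclohexa-1,4-diene-1-carboxylate | COC(=O)C1=CCC=CC1 | intermediate
4 | (cyclohexa-1,4-dien-1-yl)methanol | OCC1=CCC=CC1 | intermediate
5 | [(1R,6R)-7-oxabicyclo[4.1.0]hept-3-en-1-yl]methanol | OC[C@]12CC=CC[C@H]1O2 | intermediate
6 | benzoic acid | OC(=O)c1ccccc1 | starting material
7 | (1S,6R)-6-hydroxy-6-(hydroxymethyl)cyclohex-3-en-1-yl benzoate | O=C(O[C@H]1CC=CC[C@@]1(O)CO)c1ccccc1 | intermediate
8 | (1S,6R)-6-{[(tert-butyldimethylsilyl)oxy]methyl}-6-hydroxycyclohex-3-en-1-yl benzoate | O=C(O[C@H]1CC=CC[C@@]1(O)CO[Si](C)(C)C(C)(C)C)c1ccccc1 | intermediate
9 | (1S,6R)-3,4-trans-dibromo-6-{[(tert-butyldimethylsilyl)oxy]methyl}-6-hydroxycyclohexyl benzoate (both trans dibromides form and converge; the (1S,3R,4R,6R) isomer is drawn) | O=C(O[C@H]1C[C@@H](Br)[C@H](Br)C[C@@]1(O)CO[Si](C)(C)C(C)(C)C)c1ccccc1 | intermediate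
10 | (1S,6R)-6-{[(tert-butyldimethylsilyl)oxy]methyl}-6-hydroxycyclohexa-2,4-dien-1-yl benzoate | O=C(O[C@H]1C=CC=C[C@@]1(O)CO[Si](C)(C)C(C)(C)C)c1ccccc1 | intermediate
11 | (1S,2R,3S,6S)-2-{[(tert-butyldimethylsilyl)oxy]methyl}-2-hydroxy-7-oxabicyclo[4.1.0]hept-4-en-3-yl benzoate (C4–C5 epoxide of 10 on the face of the C6 hydroxyl) | O=C(O[C@H]1C=C[C@@H]2O[C@@H]2[C@@]1(O)CO[Si](C)(C)C(C)(C)C)c1ccccc1 | intermediate
12 | (1S,4R,5S,6S)-6-{[(tert-butyldimethylsilyl)oxy]methyl}-5,6-dihydroxycyclohex-2-ene-1,4-diyl dibenzoate | O=C(O[C@H]1C=C[C@@H](OC(=O)c2ccccc2)[C@H](O)[C@@]1(O)CO[Si](C)(C)C(C)(C)C)c1ccccc1 | intermediate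
13 | (1S,4R,5S,6S)-5,6-dihydroxy-6-(hydroxymethyl)cyclohex-2-ene-1,4-diyl dibenzoate | O=C(O[C@H]1C=C[C@@H](OC(=O)c2ccccc2)[C@H](O)[C@@]1(O)CO)c1ccccc1 | target

## Step count and least certain steps

Total step count: 8. Longest linear sequence: 8 (the route is linear; 6 enters in steps 4 and 7).

**Step 7 (key step).** The most likely failures are:
- opening of the vinyl epoxide in the conjugate sense (attack at C2) or at both allylic termini, because an allylic oxirane under Lewis acid has cationic character spread over C2–C4;
- incomplete face or site control in the epoxidation of a tertiary dienol;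
- acid-induced loss of the C1 benzoate from the diene before it reacts.

Fallback: set out from 10 and separate the two C–O bond formations by a different mechanism. Hydroxyl-directed cis-dihydroxylation of C4=C5 with OsO4·TMEDA (CH2Cl2, −78 °C), delivered by hydrogen bonding to the C6 hydroxyl, would give the all-cis triol (1S,4S,5S,6S)-6-{[(tert-butyldimethylsilyl)oxy]methyl}-4,5,6-trihydroxycyclohex-2-en-1-yl benzoate F1. Its only allylic hydroxyl (C4) is then inverted by a Mitsunobu reaction with 6 (PPh3, diisopropyl azodicarboxylate, THF, 0 °C). The sequence comes back to the route at 12.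

**Step 6.** The most likely failures are:
- capture of the bromonium ion by the free tertiary hydroxyl (bromo-etherification) instead of bromide;
- substitution of the intermediate allylic bromide by the amidine base instead of the second elimination.

Both would lower the throughput to the diene. Fallback: set out from 8 and introduce the second double bond by selenium chemistry. Anti addition of PhSeCl (CH2Cl2, −78 °C) gives the β-chloro selenide (1S,6R)-4-chloro-6-{[(tert-butyldimethylsilyl)oxy]methyl}-6-hydroxy-3-(phenylselanyl)cyclohexyl benzoate F2 (with its regioisomer). Oxidation with H2O2 and syn elimination of the selenoxide away from chlorine at room temperature gives the allylic chloride (1S,6R)-4-chloro-6-{[(tert-butyldimethylsilyl)oxy]methyl}-6-hydroxycyclohex-2-en-1-yl benzoate F3. A single mild E2 step with DBU then gives 10, where the route is rejoined. Both regioisomers converge on 10, and the new C–Cl and C–Se centres need no control.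

**Step 4.** The most likely failures are:
- migration of the benzoyl group from O1 to the free primary hydroxyl through a six-membered orthoacid;
- Lewis-acid-induced isomerisation and dehydration of the cyclohexadiene monoepoxide toward an arene.

Fallback: set out from 5 and reverse the order of protection and opening. Silylation (t-BuMe2SiCl, imidazole) gives tert-butyldimethyl{[(1R,6R)-7-oxabicyclo[4.1.0]hept-3-en-1-yl]methoxy}silane F4. Its epoxide is opened without Lewis acid by PhCO2Cs and 6 in DMF at 80 °C, a plain SN2 attack at the only non-quaternary epoxide carbon. This leads directly to 8, where the route is rejoined; 7 is bypassed.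

## Further compounds

F1 | step 7 | (1S,4S,5S,6S)-6-{[(tert-butyldimethylsilyl)oxy]methyl}-4,5,6-trihydroxycyclohex-2-en-1-yl benzoate | O=C(O[C@H]1C=C[C@H](O)[C@H](O)[C@@]1(O)CO[Si](C)(C)C(C)(C)C)c1ccccc1
F2 | step 6 | (1S,6R)-4-chloro-6-{[(tert-butyldimethylsilyl)oxy]methyl}-6-hydroxy-3-(phenylselanyl)cyclohexyl benzoate (trans adduct, one regioisomer drawn, new centres not controlled) | O=C(O[C@H]1CC([Se]c2ccccc2)C(Cl)C[C@@]1(O)CO[Si](C)(C)C(C)(C)C)c1ccccc1
F3 | step 6 | (1S,6R)-4-chloro-6-{[(tert-butyldimethylsilyl)oxy]methyl}-6-hydroxycyclohex-2-en-1-yl benzoate (C4 centre not controlled) | O=C(O[C@H]1C=CC(Cl)C[C@@]1(O)CO[Si](C)(C)C(C)(C)C)c1ccccc1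
F4 | step 4 | tert-butyldimethyl{[(1R,6R)-7-oxabicyclo[4.1.0]hept-3-en-1-yl]methoxy}silane | CC(C)(C)[Si](C)(C)OC[C@]12CC=CC[C@H]1O2
A1 | alternative 1 | (3S,4S,5S,6R)-4,5-dihydroxy-4-(hydroxymethyl)octa-1,7-diene-3,6-diyl dibenzoate | C=C[C@H](OC(=O)c1ccccc1)[C@](O)(CO)[C@@H](O)[C@H](OC(=O)c1ccccc1)C=C
A2 | alternative 2 | (1S,2R)-1,2-dihydroxycyclohexa-3,5-diene-1-carboxylic acid | OC(=O)[C@]1(O)C=CC=C[C@H]1O
A3 | alternative 2 | (1R,4S,5R,6R)-5,6-dihydroxy-6-(hydroxymethyl)cyclohex-2-ene-1,4-diyl dibenzoate (mirror image of 13) | O=C(O[C@@H]1C=C[C@H](OC(=O)c2ccccc2)[C@@H](O)[C@]1(O)CO)c1ccccc1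
A4 | alternative 2 | tert-butyl{[(3aS,7aS)-2,2-dimethyl-3a,7a-dihydro-1,3-benzodioxol-3a-yl]methoxy}dimethylsilane | CC1(C)O[C@H]2C=CC=C[C@@]2(CO[Si](C)(C)C(C)(C)C)O1
A5 | alternative 3 | (1E,3E)-buta-1,3-diene-1,4-diyl dibenzoate | O=C(O/C=C/C=C/OC(=O)c1ccccc1)c1ccccc1
A6 | alternative 3 | 2-oxo-1,3-dioxole-4-carbaldehyde | O=CC1=COC(=O)O1
A7 | alternative 3 | 3a-formyl-2-oxo-3a,4,7,7a-tetrahydro-1,3-benzodioxole-4,7-diyl dibenzoate with the ring configuration of 13 (formyl cis to both benzoates, carbonate trans) | O=C(O[C@H]1C=C[C@@H](OC(=O)c2ccccc2)[C@@H]3OC(=O)O[C@]13C=O)c1ccccc1
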